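**Assumption:** the SMILES has no stereocentre and no stereodescriptor. Any conformational chirality of the macrocycle should interconvert at room temperature. The compound is therefore made as drawn and no asymmetric step is needed.

**Ring labels:** A is the 4-hydroxy-3-aryloxyphenyl ring, B the para-phenylene, C the meta-phenylene, and D the 1,2,3-trisubstituted 2-aryloxy-3-hydroxyphenyl ring. The connectivity is A–O–B–CH2CH2–C–O–D–CH2CH2–A, an 18-membered ring.

## Retrosynthetic overview
1. The target comes from its dimethyl ether (O-demethylation), which comes from the macrocyclic A–CH=CH–D stilbene (hydrogenation).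
2. The macrocycle is the only ring formed. It is closed last, at the A–D bridge, by intramolecular McMurry coupling of an acyclic tetra-aryl dialdehyde.
3. In the dialdehyde, the A–O–B ether comes from Ullmann coupling of isovanillin with an aryl bromide. The C–O–D ether comes from SNAr of a phenol on 2-fluoro-3-methoxybenzaldehyde.
4. The central B–C bibenzyl, 3-[2-(4-bromophenyl)ethyl]phenol, comes from 4-bromostyrene and 3-iodophenol by hydroboration and iodide-selective B-alkyl Suzuki coupling.
5. The only protecting groups are the two methyl ethers already present in the commercial building blocks.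

## Route

**Step 1**
Reactants: 1, 4-bromostyrene; 2, 3-iodophenol
Product: 3, 3-[2-(4-bromophenyl)ethyl]phenol
Conditions: 1, 9-BBN (1.0 equiv), THF, 0 °C→rt; then 2 (1.1 equiv), PdCl2(dppf) (3 mol %), aq K3PO4 (4 equiv), THF–DMF, rt→40 °C
Reagents that add atoms: none (9-BBN delivers only H and the boron is lost)
Why: Anti-Markovnikov hydroboration gives the primary 2-arylethyl-9-BBN, and in the B-alkyl Suzuki–Miyaura coupling Pd inserts into C–I much faster than into C–Br at ≤40 °C, so the bromide survives (a slight excess of 2 leaves no borane to attack ArBr).

**Step 2**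
Reactants: 3; 4, 2-fluoro-3-methoxybenzaldehyde
Product: 5, 2-{3-[2-(4-bromophenyl)ethyl]phenoxy}-3-methoxybenzaldehyde
Conditions: K2CO3, DMAc, 130 °C
Reagents that add atoms: none beyond the listed reactants
Why: This is an SNAr in which the ortho-formyl group stabilises the Meisenheimer intermediate so the phenoxide of 3 displaces fluoride, while the unactivated aryl bromide is inert.

**Step 3**
Reactants: 5; 6, isovanillin (3-hydroxy-4-methoxybenzaldehyde)
Product: 7, 3-(4-{2-[3-(2-formyl-6-methoxyphenoxy)phenyl]ethyl}phenoxy)-4-methoxybenzaldehyde (acyclic A–O–B–CH2CH2–C–O–D dialdehyde)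
Conditions: 6 (1.5 equiv), CuI (20 mol %), N,N-dimethylglycine·HCl (60 mol %), Cs2CO3, dioxane, 105 °C
Reagents that add atoms: none beyond the listed reactants
Why: This ligand-accelerated Ullmann diaryl ether coupling involves only one free phenol and one aryl halide, the tertiary-amine ligand cannot condense with the aldehydes, and the non-enolisable aldehydes tolerate carbonate base.

**Step 4**
Reactants: 7
Product: 8, macrocyclic stilbene (isomarchantin C dimethyl ether with an A–CH=CH–D bridge; E/Z ratio irrelevant, Z expected to be major)
Conditions: TiCl4, Zn, THF, reflux; 7 added by syringe pump over about 20 h (effective concentration <1 mM)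
Reagents that add atoms: none
Why: In this intramolecular McMurry coupling, the saturated B–C bridge and the two ether hinges let the two formyl groups meet on low-valent Ti, and pseudo-high dilution favours 18-membered ring closure over oligomerisation.

**Step 5**
Reactants: 8
Product: 9, isomarchantin C dimethyl ether (both bridges saturated)
Conditions: H2 (1 atm), 10% Pd/C, EtOAc, rt
Reagents that add atoms: none
Why: Catalytic hydrogenation reduces either stilbene isomer to the same CH2CH2 bridge, and the aryl methyl and diaryl ethers are inert.

**Step 6**
Reactants: 9
Product: 10, isomarchantin C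
Conditions: BBr3 (6 equiv), CH2Cl2, −78 °C→rt; then H2O
Reagents that add atoms: none
Why: In this Lewis-acid aryl methyl ether cleavage, bromide attacks only the sp3 methyl carbons, so both diaryl ether C(sp2)–O bonds stay intact.

## Compound list
1 | 4-bromostyrene | C=Cc1ccc(Br)cc1 | starting material
2 | 3-iodophenol | Oc1cccc(I)c1 | starting material
3 | 3-[2-(4-bromophenyl)ethyl]phenol | Oc1cccc(CCc2ccc(Br)cc2)c1 | intermediate
4 | 2-fluoro-3-methoxybenzaldehyde | COc1cccc(C=O)c1F | starting material
5 | 2-{3-[2-(4-bromophenyl)ethyl]phenoxy}-3-methoxybenzaldehyde | COc1cccc(C=O)c1Oc1cccc(CCc2ccc(Br)cc2)c1 | intermediate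
6 | isovanillin (3-hydroxy-4-methoxybenzaldehyde) | COc1ccc(C=O)cc1O | starting material
7 | acyclic tetra-aryl dialdehyde | COc1cccc(C=O)c1Oc1cccc(CCc2ccc(Oc3cc(C=O)ccc3OC)cc2)c1 | intermediate
8 | macrocyclic stilbene, dimethyl ether (E/Z) | COc1ccc2cc1Oc1ccc(cc1)CCc1cccc(c1)Oc1c(OC)cccc1C=C2 | intermediate
9 | isomarchantin C dimethyl ether | COc1ccc2cc1Oc1ccc(cc1)CCc1cccc(c1)Oc1c(OC)cccc1CC2 | intermediate
10 | isomarchantin C | Oc1ccc2cc1Oc1ccc(cc1)CCc1cccc(c1)Oc1c(O)cccc1CC2 | target

## Summary
Total step count: 6
Longest linear sequence: 6

Steps most likely to fail, each with a fallback that changes the approach: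

1. **Step 4, McMurry macrocyclisation.** The risks are oligomers, pinacol products and ring strain.
   - Fallback: close the ring by intramolecular Wittig reaction.
   - Run Step 3 with 3-hydroxy-4-methoxybenzyl alcohol in place of 6.
   - Convert the benzylic alcohol to its phosphonium salt (PPh3·HBr, MeCN, reflux).
   - Cyclise onto the D-ring aldehyde (NaOMe, CH2Cl2, high dilution). This rejoins the route at 8 and adds one step.

2. **Step 3, Ullmann coupling.** The aryl bromide is unactivated and the phenol is ortho-substituted and rather electron-poor.
   - Fallback: make the A–O–B ether by SNAr and build outward from it.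
   - Couple 3-hydroxy-4-methoxybenzyl alcohol with 4-fluorobenzaldehyde (K2CO3, DMF).
   - Carry out a Wittig reaction with (3-hydroxybenzyl)triphenylphosphonium bromide, then hydrogenate over Pd/C.
   - Perform the SNAr with 4, then oxidise with MnO2. This gives the same dialdehyde 7 without copper.

3. **Step 1, I-over-Br selective B-alkyl Suzuki coupling.** The risk is that the bromide also couples and gives oligomers.
   - Fallback: carry out a Wittig olefination of 3-hydroxybenzaldehyde with commercial (4-bromobenzyl)triphenylphosphonium bromide.
   - Reduce the resulting stilbene with diimide (TsNHNH2, NaOAc, aq. THF, reflux), which spares C–Br. This gives 3 and adds one step.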